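**Strategy.** The route rests on cutting the pyran ring (ring C) of the third flavan unit at C2–C3 together with its C4–C8 interflavan bond. In one operation a chiral Brønsted acid ionises an acyclic O-aryl α-acyloxy acetal; the resulting oxocarbenium ion is attacked by a (Z)-β-acetoxystyrene (Prins cyclisation), closing ring C with C2 and C3 cis and leaving a C4 cation that ring A of this unit (O1, 5-O, 7-O) stabilises – the biogenetic extension-unit cation – which C8 of protected catechin captures. The precursor is a phloroglucinol-derived aryl ether with an enol acetate side chain; the two upper epicatechin units come from (−)-epicatechin and are attached by a known 4→8 condensation.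

Key step: step 7

Remarks on the chemistry: flavan numbering (O1, C2, C3, C4, C4a, C5–C8, C8a) is used and the units are counted 1–4 from the top epicatechin to the bottom catechin. Compound 9 is used as the racemate at its acetal carbon, which is planarised on ionisation. The antipode of the chiral acid in step 7 is the one that delivers the 2R,3R ring.

**Step 1**
Reactants: 1 3,5-bis(benzyloxy)phenol
Product: 2 2,4-bis(benzyloxy)-6-hydroxybenzaldehyde
Conditions: (CH2O)n, MgCl2, Et3N, MeCN, reflux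
Reagents that add atoms: formaldehyde (as paraformaldehyde), C=O
Why: Magnesium-phenoxide-directed ortho-formylation (Casnati–Skattebøl reaction) places the formyl group only ortho to the free hydroxyl, and the two ortho positions of 1 are equivalent.

**Step 2**
Reactants: 2 2,4-bis(benzyloxy)-6-hydroxybenzaldehyde
Product: 3 2,4-bis(benzyloxy)-6-(triisopropylsilyloxy)benzaldehyde
Conditions: TIPSOTf, 2,6-lutidine, CH2Cl2, 0 °C
Reagents that add atoms: triisopropylsilyl trifluoromethanesulfonate, CC(C)[Si](C(C)C)(C(C)C)OS(=O)(=O)C(F)(F)F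
Why: Silylation of the hydrogen-bonded phenol with the reactive silyl triflate masks O1 so that the later ortho-alkyne cannot close to a benzofuran.

**Step 3**
Reactants: 3 2,4-bis(benzyloxy)-6-(triisopropylsilyloxy)benzaldehyde
Product: 4 [3,5-bis(benzyloxy)-2-ethynylphenoxy]triisopropylsilane
Conditions: dimethyl (1-diazo-2-oxopropyl)phosphonate, K2CO3, MeOH/THF, 0 °C to rt
Reagents that add atoms: dimethyl (1-diazo-2-oxopropyl)phosphonate (Bestmann–Ohira reagent), COP(=O)(OC)C(=[N+]=[N-])C(C)=O
Why: Seyferth–Gilbert homologation with the Bestmann–Ohira reagent converts the aryl aldehyde into the terminal alkyne under carbonate conditions that the bulky aryl silyl ether and the benzyl ethers should tolerate.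

**Step 4**
Reactants: 4 [3,5-bis(benzyloxy)-2-ethynylphenoxy]triisopropylsilane
Product: 5 (Z)-2-[2,4-bis(benzyloxy)-6-(triisopropylsilyloxy)phenyl]ethenyl acetate
Conditions: AcOH (1.3 equiv), [RuCl2(p-cymene)]2 (1 mol%), P(4-ClC6H4)3 (3 mol%), DMAP (4 mol%), toluene, 60 °C
Reagents that add atoms: acetic acid, CC(=O)O
Why: Ruthenium-vinylidene-mediated anti-Markovnikov hydro-acyloxylation of the terminal alkyne puts acetate on the terminal carbon and should give the Z enol ester, because carboxylate attacks the vinylidene α-carbon and protonolysis then leaves acetate and aryl cis.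

**Step 5**
Reactants: 5 (Z)-2-[2,4-bis(benzyloxy)-6-(triisopropylsilyloxy)phenyl]ethenyl acetate; 6 3,4-bis(benzyloxy)benzaldehyde
Product: 9 (Z)-2-{2,4-bis(benzyloxy)-6-[(3,4-bis(benzyloxy)phenyl)(pivaloyloxy)methoxy]phenyl}ethenyl acetate, via α-chlorobenzyl pivalate 7 (not isolated), via tetrabutylammonium phenoxide 8 (not isolated)
Conditions: 6, PivCl, ZnCl2 (2 mol%), CH2Cl2, 0 °C; separately 5, Bu4N[Ph3SiF2] (1.1 equiv), THF, −20 °C; then combine, −40 to 0 °C
Reagents that add atoms: pivaloyl chloride, CC(C)(C)C(Cl)=O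
Why: Lewis-acid-catalysed addition of the acyl chloride to aldehyde 6 gives α-chloroalkyl ester 7, which O-alkylates the fluoride-liberated phenoxide 8 at low temperature (acyloxyalkylation, as in pivaloyloxymethyl ether formation) and so installs the O1–C2 bond at the acetal oxidation level; the acetal centre forms as a racemate and is erased in step 7.

**Step 6**
Reactants: 10 (+)-catechin
Product: 11 5,7,3',4'-tetra-O-benzyl-(+)-catechin
Conditions: BnBr (4.4 equiv), K2CO3, DMF, 0 °C to rt
Reagents that add atoms: benzyl bromide, BrCc1ccccc1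
Why: Williamson benzylation takes only the four phenols, which are far more acidic than the secondary 3-OH, and does not touch C2 or C3.

**Step 7**
Reactants: 9 (Z)-2-{2,4-bis(benzyloxy)-6-[(3,4-bis(benzyloxy)phenyl)(pivaloyloxy)methoxy]phenyl}ethenyl acetate; 11 5,7,3',4'-tetra-O-benzyl-(+)-catechin (4 equiv)
Product: 13 3-O-acetyl-5,7,3',4'-tetra-O-benzylepicatechin-(4β→8)-5,7,3',4'-tetra-O-benzylcatechin, via 4β-pivaloyloxyflavan-3-yl acetate 12 (not isolated)
Conditions: IDPi (chiral imidodiphosphorimidate Brønsted acid with 3,3'-diaryl-BINOL backbones and P=NTf groups, 5 mol%), 4 Å MS, CH2Cl2, −78 to −50 °C; then TMSOTf (10 mol%), −78 to −40 °C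
Reagents that add atoms: none
Why: Proposed new method: the chiral acid protonates the acetal pivalate of 9, PivOH leaves, and the (E)-O-aryl oxocarbenium ion, paired with the confined chiral anion, is attacked at C2 by the acetoxy-bearing carbon C3 of the (Z)-β-acetoxystyrene, because the charge then lands on C4, where O1, 5-OBn and 7-OBn of ring A (ortho, ortho, para) and the neighbouring 3-acetate stabilise it, while the acyl group has switched off the opposite enol-ether polarisation. The closest known reaction types are the confined-Brønsted-acid-catalysed asymmetric Prins cyclisation of aldehydes with homoallylic alcohols and the Lewis-acid Prins cyclisation of α-acyloxy ethers; new are the O-aryl oxocarbenium ion and the β-acyloxystyrene terminator. Ring C of unit 3 closes by C2–C3 bond formation in a 6-endo-trig cation–olefin mode through a half-chair transition state. C2 and C3 arise together: the pseudo-equatorial aryl of the (E)-oxocarbenium ion and the Z alkene (acetoxy pseudo-axial) should give the 2,3-cis ring, and the chiral counter-anion selects the face (antipode chosen for 2R,3R). C4 is set when the flavan-4-yl cation, stored reversibly as pivalate 12, is attacked by C8 of 11 anti to the axial 3-acetoxy group (acyloxonium participation), which should give the 3,4-trans (4β) bond. The step needs C3- rather than C4-attack (secured by the enol ester and the trioxygenated ring A), C8 selectivity in 11 (the usual site of attack in tetra-O-benzylflavan-3-ols) and suppression of self-condensation (excess 11, low temperature).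

**Step 8**
Reactants: 13 3-O-acetyl-5,7,3',4'-tetra-O-benzylepicatechin-(4β→8)-5,7,3',4'-tetra-O-benzylcatechin
Product: 14 5,7,3',4'-tetra-O-benzylepicatechin-(4β→8)-5,7,3',4'-tetra-O-benzylcatechin (octa-O-benzylprocyanidin B1)
Conditions: NaOMe (cat.), MeOH/THF, rt to 40 °C
Reagents that add atoms: none
Why: Zemplén transesterification removes the only ester, while benzyl ethers and the interflavan bond are inert to catalytic methoxide.

**Step 9**
Reactants: 15 (−)-epicatechin
Product: 16 5,7,3',4'-tetra-O-benzyl-(−)-epicatechin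
Conditions: BnBr (4.4 equiv), K2CO3, DMF, 0 °C to rt
Reagents that add atoms: benzyl bromide, BrCc1ccccc1
Why: Williamson benzylation of the four phenols, as in step 6, leaves the 3-OH and both stereocentres untouched.

**Step 10**
Reactants: 16 5,7,3',4'-tetra-O-benzyl-(−)-epicatechin
Product: 17 4β-(2-ethoxyethoxy)-5,7,3',4'-tetra-O-benzylepicatechin
Conditions: DDQ (2 equiv), 2-ethoxyethanol, CH2Cl2, rt
Reagents that add atoms: 2-ethoxyethanol, CCOCCO
Why: DDQ abstracts hydride from the C4 methylene activated by ring A, and the alcohol captures the benzylic cation anti to the axial 3-OH (oxidative benzylic etherification), which should give the 3,4-trans (4β) ether.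

**Step 11**
Reactants: 17 4β-(2-ethoxyethoxy)-5,7,3',4'-tetra-O-benzylepicatechin; 16 5,7,3',4'-tetra-O-benzyl-(−)-epicatechin (4 equiv)
Product: 18 5,7,3',4'-tetra-O-benzylepicatechin-(4β→8)-5,7,3',4'-tetra-O-benzylepicatechin (octa-O-benzylprocyanidin B2)
Conditions: TMSOTf (cat.), CH2Cl2, −78 °C
Reagents that add atoms: none
Why: TMSOTf ionises the C4 ether to the flavan-4-yl cation, which undergoes Friedel–Crafts attack by C8 of excess 16 anti to the axial 3-OH and so sets the 4β (3,4-trans) interflavan bond.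

**Step 12**
Reactants: 18 octa-O-benzylprocyanidin B2
Product: 19 octa-O-benzylprocyanidin B2 carrying a 4β-(2-ethoxyethoxy) group on its lower unit
Conditions: DDQ (2 equiv), 2-ethoxyethanol, CH2Cl2, rt
Reagents that add atoms: 2-ethoxyethanol, CCOCCO
Why: The same DDQ-mediated benzylic oxidation acts only on the lower unit, which alone has a C4 methylene (the C4–H of the upper unit is shielded by two flanking aryl groups), and the alkoxy group again enters trans to the 3-OH.

**Step 13**
Reactants: 19 octa-O-benzylprocyanidin B2 4β-(2-ethoxyethyl) ether; 14 octa-O-benzylprocyanidin B1 (2 equiv)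
Product: 20 hexadeca-O-benzylarecatannin a2
Conditions: TMSOTf (cat.), CH2Cl2, −40 °C
Reagents that add atoms: none
Why: TMSOTf-promoted Friedel–Crafts 4→8 condensation of a dimeric electrophile with a dimeric nucleophile: the cation from 19 should be attacked by C8 of ring A of unit 3 in 14, its most accessible nucleophilic carbon, anti to the 3-OH, which sets the third 4β interflavan bond.

**Step 14**
Reactants: 20 hexadeca-O-benzylarecatannin a2
Product: 21 arecatannin a2
Conditions: H2 (1 atm), Pd(OH)2/C, THF/MeOH/H2O, rt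
Reagents that add atoms: none
Why: Hydrogenolysis of the sixteen benzyl ethers is neutral and should leave the acid- and base-sensitive interflavan bonds and all twelve stereocentres intact.

**Compound list**

1 | 3,5-bis(benzyloxy)phenol | Oc1cc(OCc2ccccc2)cc(OCc2ccccc2)c1 | starting material
2 | 2,4-bis(benzyloxy)-6-hydroxybenzaldehyde | O=Cc1c(O)cc(OCc2ccccc2)cc1OCc1ccccc1 | intermediate
3 | 2,4-bis(benzyloxy)-6-(triisopropylsilyloxy)benzaldehyde | O=Cc1c(O[Si](C(C)C)(C(C)C)C(C)C)cc(OCc2ccccc2)cc1OCc1ccccc1 | intermediate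
4 | [3,5-bis(benzyloxy)-2-ethynylphenoxy]triisopropylsilane | C#Cc1c(O[Si](C(C)C)(C(C)C)C(C)C)cc(OCc2ccccc2)cc1OCc1ccccc1 | intermediate
5 | (Z)-2-[2,4-bis(benzyloxy)-6-(triisopropylsilyloxy)phenyl]ethenyl acetate | CC(=O)O/C=C\c1c(O[Si](C(C)C)(C(C)C)C(C)C)cc(OCc2ccccc2)cc1OCc1ccccc1 | intermediate
6 | 3,4-bis(benzyloxy)benzaldehyde | O=Cc1ccc(OCc2ccccc2)c(OCc2ccccc2)c1 | starting material
7 | [3,4-bis(benzyloxy)phenyl](chloro)methyl pivalate (racemic, not isolated) | CC(C)(C)C(=O)OC(Cl)c1ccc(OCc2ccccc2)c(OCc2ccccc2)c1 | intermediate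
8 | (Z)-2-[2,4-bis(benzyloxy)-6-hydroxyphenyl]ethenyl acetate (formed as its tetrabutylammonium phenoxide, not isolated) | CC(=O)O/C=C\c1c(O)cc(OCc2ccccc2)cc1OCc1ccccc1 | intermediate
9 | (Z)-2-{2,4-bis(benzyloxy)-6-[(3,4-bis(benzyloxy)phenyl)(pivaloyloxy)methoxy]phenyl}ethenyl acetate (racemic at the acetal carbon) | CC(=O)O/C=C\c1c(OC(OC(=O)C(C)(C)C)c2ccc(OCc3ccccc3)c(OCc3ccccc3)c2)cc(OCc2ccccc2)cc1OCc1ccccc1 | intermediate
10 | (+)-catechin (2R,3S) | Oc1cc(O)c2c(c1)O[C@H](c1ccc(O)c(O)c1)[C@@H](O)C2 | starting material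
11 | 5,7,3',4'-tetra-O-benzyl-(+)-catechin | c3ccccc3COc1cc(OCc3ccccc3)c2c(c1)O[C@H](c1ccc(OCc3ccccc3)c(OCc3ccccc3)c1)[C@@H](O)C2 | intermediate
12 | 3-O-acetyl-4β-pivaloyloxy-5,7,3',4'-tetra-O-benzylepicatechin (2,3-cis, 3,4-trans; not isolated) | c3ccccc3COc1cc(OCc3ccccc3)c2c(c1)O[C@H](c1ccc(OCc3ccccc3)c(OCc3ccccc3)c1)[C@H](OC(C)=O)[C@H]2OC(=O)C(C)(C)C | intermediate
13 | 3-O-acetyl-5,7,3',4'-tetra-O-benzylepicatechin-(4β→8)-5,7,3',4'-tetra-O-benzylcatechin | c3ccccc3COc1cc(OCc3ccccc3)c2c(c1)O[C@H](c1ccc(OCc3ccccc3)c(OCc3ccccc3)c1)[C@H](OC(C)=O)[C@H]2c1c(OCc3ccccc3)cc(OCc3ccccc3)c2c1O[C@H](c1ccc(OCc3ccccc3)c(OCc3ccccc3)c1)[C@@H](O)C2 | intermediate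
14 | octa-O-benzylprocyanidin B1 | c3ccccc3COc1cc(OCc3ccccc3)c2c(c1)O[C@H](c1ccc(OCc3ccccc3)c(OCc3ccccc3)c1)[C@H](O)[C@H]2c1c(OCc3ccccc3)cc(OCc3ccccc3)c2c1O[C@H](c1ccc(OCc3ccccc3)c(OCc3ccccc3)c1)[C@@H](O)C2 | intermediate
15 | (−)-epicatechin (2R,3R) | Oc1cc(O)c2c(c1)O[C@H](c1ccc(O)c(O)c1)[C@H](O)C2 | starting material
16 | 5,7,3',4'-tetra-O-benzyl-(−)-epicatechin | c3ccccc3COc1cc(OCc3ccccc3)c2c(c1)O[C@H](c1ccc(OCc3ccccc3)c(OCc3ccccc3)c1)[C@H](O)C2 | intermediate
17 | 4β-(2-ethoxyethoxy)-5,7,3',4'-tetra-O-benzylepicatechin | c3ccccc3COc1cc(OCc3ccccc3)c2c(c1)O[C@H](c1ccc(OCc3ccccc3)c(OCc3ccccc3)c1)[C@H](O)[C@H]2OCCOCC | intermediate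
18 | octa-O-benzylprocyanidin B2 | c3ccccc3COc1cc(OCc3ccccc3)c2c(c1)O[C@H](c1ccc(OCc3ccccc3)c(OCc3ccccc3)c1)[C@H](O)[C@H]2c1c(OCc3ccccc3)cc(OCc3ccccc3)c2c1O[C@H](c1ccc(OCc3ccccc3)c(OCc3ccccc3)c1)[C@H](O)C2 | intermediate
19 | octa-O-benzylprocyanidin B2 with a 4β-(2-ethoxyethoxy) group on the lower unit | c3ccccc3COc1cc(OCc3ccccc3)c2c(c1)O[C@H](c1ccc(OCc3ccccc3)c(OCc3ccccc3)c1)[C@H](O)[C@H]2c1c(OCc3ccccc3)cc(OCc3ccccc3)c2c1O[C@H](c1ccc(OCc3ccccc3)c(OCc3ccccc3)c1)[C@H](O)[C@H]2OCCOCC | intermediate
20 | hexadeca-O-benzylarecatannin a2 | c3ccccc3COc1cc(OCc3ccccc3)c2c(c1)O[C@H](c1ccc(OCc3ccccc3)c(OCc3ccccc3)c1)[C@H](O)[C@H]2c1c(OCc3ccccc3)cc(OCc3ccccc3)c2c1O[C@H](c1ccc(OCc3ccccc3)c(OCc3ccccc3)c1)[C@H](O)[C@H]2c1c(OCc3ccccc3)cc(OCc3ccccc3)c2c1O[C@H](c1ccc(OCc3ccccc3)c(OCc3ccccc3)c1)[C@H](O)[C@H]2c1c(OCc3ccccc3)cc(OCc3ccccc3)c2c1O[C@H](c1ccc(OCc3ccccc3)c(OCc3ccccc3)c1)[C@@H](O)C2 | intermediate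
21 | arecatannin a2, epicatechin-(4β→8)-epicatechin-(4β→8)-epicatechin-(4β→8)-catechin | Oc1cc(O)c2c(c1)O[C@H](c1ccc(O)c(O)c1)[C@H](O)[C@H]2c1c(O)cc(O)c2c1O[C@H](c1ccc(O)c(O)c1)[C@H](O)[C@H]2c1c(O)cc(O)c2c1O[C@H](c1ccc(O)c(O)c1)[C@H](O)[C@H]2c1c(O)cc(O)c2c1O[C@H](c1ccc(O)c(O)c1)[C@@H](O)C2 | target

**Total step count:** 14.

**Longest linear sequence:** 9 steps (steps 1, 2, 3, 4, 5, 7, 8, 13, 14; from 1 to 21).

**Steps most likely to fail**

1. Step 7. What may go wrong: the ion pair may discriminate the two faces poorly, the enol acetate may attack through C4 and close a five-membered ring, or the C4 cation may condense with ring A of a second molecule. Fallback with known reactions only, setting out from 1 and coming back to the route at 16 and then at 14: 1 is O-allylated (allyl bromide, K2CO3, acetone) to 1-(allyloxy)-3,5-bis(benzyloxy)benzene F1. Aromatic Claisen rearrangement (N,N-diethylaniline, 190 °C) gives 2-allyl-3,5-bis(benzyloxy)phenol F2. Acylation with 3,4-bis(benzyloxy)benzoyl chloride (Et3N, DMAP, CH2Cl2) gives 2-allyl-3,5-bis(benzyloxy)phenyl 3,4-bis(benzyloxy)benzoate F3. A titanium-ethylidene olefinic-ester cyclisation (TiCl4, Zn, PbCl2 cat., TMEDA, CH3CHBr2, THF, 65 °C) joins the ester carbon to the internal allyl carbon and so closes ring C through a C2=C3 double bond, giving 5,7-bis(benzyloxy)-2-[3,4-bis(benzyloxy)phenyl]-4H-chromene F4. Asymmetric hydroboration with monoisopinocampheylborane and oxidation with NaBO3 adds H to C2 and OH to C3 on the same face and should give the 2,3-trans alcohol 11 (borane antipode chosen for 2R,3S). Dess–Martin oxidation gives (2R)-5,7-bis(benzyloxy)-2-[3,4-bis(benzyloxy)phenyl]chroman-3-one F5, and LiBH(s-Bu)3 at −78 °C should deliver hydride to the less hindered face and give the 2,3-cis alcohol 16. Step 10 then gives 17, whose TMSOTf-catalysed condensation with 11 (conditions of step 11) gives 14 directly, so that steps 2–5, 7 and 8 fall away.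

2. Step 5. What may go wrong: acetyl transfer from the enol acetate to the liberated phenoxide, and ionisation or hydrolysis of the acyloxy acetal during isolation. Fallback that never isolates the acetal, setting out from 5 and coming back at 13: 5 is desilylated with Bu4NF buffered with AcOH (THF, 0 °C) and the neutral phenol 8 is isolated. Aldehyde 6 is converted with pivalic anhydride and Sc(OTf)3 (cat.) into the acylal [3,4-bis(benzyloxy)phenyl]methylene dipivalate F6. Phenol 8, F6 and 11 are then combined under the chiral acid of step 7; acid-catalysed acylal exchange should generate 9 in the flask, which cyclises and couples as in step 7 to give 13.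

3. Step 13. What may go wrong: self-condensation of the dimeric electrophile, and attack at C6 or at the lower catechin ring of 14 instead of C8 of unit 3. Fallback by two single-unit extensions, setting out from 14 and coming back at 20: 14 (3 equiv) is condensed with monomeric electrophile 17 (TMSOTf cat., CH2Cl2, −78 °C) to give the dodeca-O-benzyl trimer epicatechin-(4β→8)-epicatechin-(4β→8)-catechin F7. F7 (in excess, recovered) is condensed with 17 again under the same conditions to give 20, so that steps 11 and 12 fall away.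

**Further compounds**

F1 | step 7 | 1-(allyloxy)-3,5-bis(benzyloxy)benzene | C=CCOc1cc(OCc2ccccc2)cc(OCc2ccccc2)c1
F2 | step 7 | 2-allyl-3,5-bis(benzyloxy)phenol | C=CCc1c(O)cc(OCc2ccccc2)cc1OCc1ccccc1
F3 | step 7 | 2-allyl-3,5-bis(benzyloxy)phenyl 3,4-bis(benzyloxy)benzoate | C=CCc1c(OC(=O)c2ccc(OCc3ccccc3)c(OCc3ccccc3)c2)cc(OCc2ccccc2)cc1OCc1ccccc1
F4 | step 7 | 5,7-bis(benzyloxy)-2-[3,4-bis(benzyloxy)phenyl]-4H-chromene | c3ccccc3COc1cc(OCc3ccccc3)c2c(c1)OC(c1ccc(OCc3ccccc3)c(OCc3ccccc3)c1)=CC2
F5 | step 7 | (2R)-5,7-bis(benzyloxy)-2-[3,4-bis(benzyloxy)phenyl]chroman-3-one | c3ccccc3COc1cc(OCc3ccccc3)c2c(c1)O[C@H](c1ccc(OCc3ccccc3)c(OCc3ccccc3)c1)C(=O)C2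
F6 | step 5 | [3,4-bis(benzyloxy)phenyl]methylene dipivalate | CC(C)(C)C(=O)OC(OC(=O)C(C)(C)C)c1ccc(OCc2ccccc2)c(OCc2ccccc2)c1
F7 | step 13 | dodeca-O-benzyl epicatechin-(4β→8)-epicatechin-(4β→8)-catechin | c3ccccc3COc1cc(OCc3ccccc3)c2c(c1)O[C@H](c1ccc(OCc3ccccc3)c(OCc3ccccc3)c1)[C@H](O)[C@H]2c1c(OCc3ccccc3)cc(OCc3ccccc3)c2c1O[C@H](c1ccc(OCc3ccccc3)c(OCc3ccccc3)c1)[C@H](O)[C@H]2c1c(OCc3ccccc3)cc(OCc3ccccc3)c2c1O[C@H](c1ccc(OCc3ccccc3)c(OCc3ccccc3)c1)[C@@H](O)C2
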